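The chroman is cut at O1–C8a and C4–C4a. On ring A the ether oxygen O1 (on C8a) stands para to the oxygen on C6, so the pyran can be grown onto a 4-alkylphenol whose hydroxyl ends up as the C6 oxygen. In one operation an iodine(III) oxidant closes the side-chain alcohol onto the alkyl-bearing para carbon (spiro ether), after which a Lewis acid moves the C4 methylene over to the adjacent unsubstituted ring carbon, delivering the chroman-6-ol. The precursor is an (S)-2-aryl-3-(4-hydroxy-2,3-dimethoxyphenyl)propan-1-ol made by oxazolidinone-controlled benzylation; ring B travels as a fully substituted, benzyl-protected tetramethoxyphenol and is turned into the quinone last.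

Key step: step 13

Remark: the stereocentre is S from 21 to 28, because the ranking at that carbon (CH2O or C=O > ring B > CH2Ar > H) does not change. Metal species are written with covalent metal bonds, and the spiro carbon of 24 (both epimers, convergent) is left undefined.

Step 1
Reactants: 1 3,4,5-trimethoxyphenol
Product: 2 5-(benzyloxy)-1,2,3-trimethoxybenzene
Conditions: BnBr, K2CO3, DMF, rt
Reagents that add atoms: benzyl bromide, BrCc1ccccc1
Why: Williamson ether synthesis on the phenoxide; the benzyl group marks the one ring-B oxygen that is to be freed by hydrogenolysis before the final oxidation.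

Step 2
Reactants: 2 5-(benzyloxy)-1,2,3-trimethoxybenzene
Product: 3 1-(benzyloxy)-2,6-dibromo-3,4,5-trimethoxybenzene
Conditions: NBS (2.1 equiv), MeCN, 0 °C → rt
Reagents that add atoms: N-bromosuccinimide, O=C1CCC(=O)N1Br
Why: Electrophilic aromatic bromination: the two remaining ring hydrogens are equivalent and each lies ortho or para to three alkoxy groups, so double bromination should give a single symmetric product with no regiochemical issue.

Step 3
Reactants: 3 1-(benzyloxy)-2,6-dibromo-3,4,5-trimethoxybenzene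
Product: 6 2-(benzyloxy)-3-bromo-4,5,6-trimethoxyphenol, via aryllithium 4 (not isolated), via lithium aryl(trimethoxy)borate 5 (not isolated)
Conditions: n-BuLi (1.0 equiv), THF, −78 °C; B(OMe)3, −78 → 0 °C; then AcOH, 30% aq. H2O2, 0 °C → rt
Reagents that add atoms: hydrogen peroxide, OO
Why: Bromine–lithium exchange at one of two equivalent bromides (a second exchange on an aryllithium is unfavourable), borylation and peroxide-induced boron-to-oxygen aryl migration (boronate oxidation) replace one bromine by hydroxyl, and the low temperature keeps the lithiated benzyl ether from Wittig rearrangement.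

Step 4
Reactants: 6 2-(benzyloxy)-3-bromo-4,5,6-trimethoxyphenol
Product: 7 1-(benzyloxy)-2-bromo-3,4,5,6-tetramethoxybenzene
Conditions: MeI, K2CO3, DMF, rt
Reagents that add atoms: iodomethane, CI
Why: Williamson O-methylation of the hindered phenoxide completes the pentaoxygenated ring and leaves one bromide as the handle for the side chain.

Step 5
Reactants: 7 1-(benzyloxy)-2-bromo-3,4,5,6-tetramethoxybenzene; 8 ethyl bromoacetate
Product: 11 [2-(benzyloxy)-3,4,5,6-tetramethoxyphenyl]acetic acid, via Reformatsky reagent 9 (not isolated), via ethyl arylacetate 10 (not isolated)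
Conditions: 8, Zn dust (TMSCl-activated), THF, 40 °C; then 7, Pd(dba)2 (2 mol %), Q-Phos (2 mol %), THF, rt → 60 °C; then LiOH, MeOH/H2O, 50 °C; aq. HCl
Reagents that add atoms: lithium hydroxide, [Li+].[OH-]
Why: Palladium-catalysed cross-coupling of an aryl bromide with a zinc ester enolate (Negishi-type α-arylation with a Reformatsky reagent) runs under neutral conditions that spare the benzyl ether, a bulky electron-rich phosphine is chosen for the doubly ortho-substituted bromide, and saponification in the same flask allows isolation of the acid by extraction.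

Step 6
Reactants: 11 [2-(benzyloxy)-3,4,5,6-tetramethoxyphenyl]acetic acid; 12 (4S)-4-benzyl-1,3-oxazolidin-2-one
Product: 14 (4S)-4-benzyl-3-{[2-(benzyloxy)-3,4,5,6-tetramethoxyphenyl]acetyl}-1,3-oxazolidin-2-one, via mixed pivalic anhydride 13 (not isolated)
Conditions: PivCl, Et3N, THF, −20 °C; then 12, LiCl, −20 °C → rt
Reagents that add atoms: none
Why: N-Acylation of the oxazolidinone via the mixed pivalic anhydride (triethylamine/lithium chloride protocol), in which the nucleophile attacks the unhindered arylacetyl carbonyl and not the pivaloyl one.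

Step 7
Reactants: 15 2,3-dimethoxyphenol
Product: 16 (2,3-dimethoxyphenoxy)tri(propan-2-yl)silane
Conditions: TIPSCl, imidazole, DMF, rt
Reagents that add atoms: chlorotri(propan-2-yl)silane, CC(C)[Si](Cl)(C(C)C)C(C)C
Why: Silylation of the phenol with a bulky silyl chloride gives an ether that tolerates organolithium, enolate and borohydride reagents and does not coordinate lithium in the next step.

Step 8
Reactants: 16 (2,3-dimethoxyphenoxy)tri(propan-2-yl)silane
Product: 18 {2,3-dimethoxy-4-[(triisopropylsilyl)oxy]phenyl}methanol, via aryllithium 17 (not isolated)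
Conditions: n-BuLi, TMEDA, Et2O, 0 °C → rt; then (CH2O)n, 0 °C → rt
Reagents that add atoms: paraformaldehyde (reacts as formaldehyde), C=O
Why: Directed ortho-metalation: the 3-methoxy group is the only coordinating substituent with a free neighbouring position (C4, para to the silyloxy group), the hindered silyl ether does not direct, and the aryllithium adds to formaldehyde to give the benzylic alcohol.

Step 9
Reactants: 18 {2,3-dimethoxy-4-[(triisopropylsilyl)oxy]phenyl}methanol
Product: 19 [4-(bromomethyl)-2,3-dimethoxyphenoxy]tri(propan-2-yl)silane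
Conditions: PBr3 (0.4 equiv), Et2O, 0 °C; used crude
Reagents that add atoms: phosphorus tribromide, BrP(Br)Br
Why: Conversion of an electron-rich benzylic alcohol into the bromide with phosphorus tribromide is fast at 0 °C, and the aryl triisopropylsilyl ether should survive the short contact with HBr.

Step 10
Reactants: 14 (4S)-4-benzyl-3-{[2-(benzyloxy)-3,4,5,6-tetramethoxyphenyl]acetyl}-1,3-oxazolidin-2-one; 19 [4-(bromomethyl)-2,3-dimethoxyphenoxy]tri(propan-2-yl)silane
Product: 21 (4S)-4-benzyl-3-[(2S)-2-[2-(benzyloxy)-3,4,5,6-tetramethoxyphenyl]-3-{2,3-dimethoxy-4-[(triisopropylsilyl)oxy]phenyl}propanoyl]-1,3-oxazolidin-2-one, via sodium enolate 20 (not isolated)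
Conditions: NaHMDS, THF, −78 °C; then 19, −78 → −40 °C
Reagents that add atoms: none
Why: Evans asymmetric alkylation: the sodium-chelated (Z)-enolate is shielded on one face by the C4 benzyl group of the (4S)-auxiliary, so the benzylic bromide adds from the opposite face and fixes the (S) configuration of the future C3.

Step 11
Reactants: 21 (4S)-4-benzyl-3-[(2S)-2-[2-(benzyloxy)-3,4,5,6-tetramethoxyphenyl]-3-{2,3-dimethoxy-4-[(triisopropylsilyl)oxy]phenyl}propanoyl]-1,3-oxazolidin-2-one
Product: 22 (2S)-2-[2-(benzyloxy)-3,4,5,6-tetramethoxyphenyl]-3-{2,3-dimethoxy-4-[(triisopropylsilyl)oxy]phenyl}propan-1-ol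
Conditions: LiBH4, MeOH (1 equiv), THF, 0 °C
Reagents that add atoms: none
Why: Reductive removal of the auxiliary: borohydride attacks the exocyclic imide carbonyl and reduces it to the primary alcohol without enolising the α-stereocentre, while silyl and benzyl ethers are inert.

Step 12
Reactants: 22 (2S)-2-[2-(benzyloxy)-3,4,5,6-tetramethoxyphenyl]-3-{2,3-dimethoxy-4-[(triisopropylsilyl)oxy]phenyl}propan-1-ol
Product: 23 4-[(2S)-2-[2-(benzyloxy)-3,4,5,6-tetramethoxyphenyl]-3-hydroxypropyl]-2,3-dimethoxyphenol
Conditions: TBAF, THF, 0 °C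
Reagents that add atoms: none
Why: Fluoride-mediated desilylation, driven by the strength of the Si–F bond, releases the para-alkylphenol and leaves the benzyl ether and the alcohol untouched.

Step 13
Reactants: 23 4-[(2S)-2-[2-(benzyloxy)-3,4,5,6-tetramethoxyphenyl]-3-hydroxypropyl]-2,3-dimethoxyphenol
Product: 25 (3S)-3-[2-(benzyloxy)-3,4,5,6-tetramethoxyphenyl]-7,8-dimethoxychroman-6-ol, via spirodienone 24 (not isolated)
Conditions: PhI(OAc)2 (1.05 equiv), (CF3)2CHOH/CH2Cl2, 0 °C; concentrate; then BF3·OEt2, CH2Cl2, −40 → 0 °C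
Reagents that add atoms: none
Why: The phenol binds to iodine(III) and iodobenzene departs, leaving an electron-poor (phenoxenium-like) ring that is trapped at its alkyl-bearing para carbon by the primary alcohol of the side chain in a 5-exo-trig closure, which makes the C8a–O1 bond and the 1-oxaspiro[4.5]decadienone 24. Coordination of BF3 to the dienone carbonyl then starts a dienone–phenol rearrangement in which the C4 methylene undergoes a 1,2-shift to the neighbouring CH carbon (new C4–C4a bond), so the pyran ring is closed by enlargement of the five-membered spiro ether, and loss of a proton restores the aromatic ring as the chroman-6-ol. The closest known reaction type is the hypervalent-iodine spiroetherification of 4-(3-hydroxypropyl)phenols followed by acid-induced quinol-ether rearrangement with alkyl migration. No lasting stereocentre is created: the spiro centre forms without control and disappears on aromatisation, and C3 is never next to a cationic or enolisable carbon, so its configuration is carried through. Ring B should not be touched, since all its oxygens are etherified, iodine(III) engages free phenols preferentially and the ring has no hydrogen for an electrophilic side reaction, and the non-nucleophilic fluoroalcohol leaves the internal hydroxyl as the only competent nucleophile. Two further selectivities are needed: the alkyl group and not the ether oxygen has to move, which is favoured because the oxygen that stays behind turns the vacated centre into an oxocarbenium ion, and it has to move toward C4a, which is ensured because C4a carries the only hydrogen whose loss restores aromaticity, a shift toward the methoxylated C8 being a reversible dead end.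

Step 14
Reactants: 25 (3S)-3-[2-(benzyloxy)-3,4,5,6-tetramethoxyphenyl]-7,8-dimethoxychroman-6-ol
Product: 26 (3S)-3-[2-(benzyloxy)-3,4,5,6-tetramethoxyphenyl]-6,7,8-trimethoxychromane
Conditions: MeI, K2CO3, acetone, 50 °C
Reagents that add atoms: iodomethane, CI
Why: Williamson O-methylation of the C6 phenol completes ring A and removes the oxidisable hydroquinone mono-ether hydroxyl before the last step.

Step 15
Reactants: 26 (3S)-3-[2-(benzyloxy)-3,4,5,6-tetramethoxyphenyl]-6,7,8-trimethoxychromane
Product: 27 2,3,4,5-tetramethoxy-6-[(3S)-6,7,8-trimethoxychroman-3-yl]phenol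
Conditions: H2 (1 atm), 10% Pd/C, EtOAc/EtOH, rt
Reagents that add atoms: none
Why: Catalytic hydrogenolysis cleaves only the benzylic C–O bond of the ring-B ether; aryl methyl ethers, the chroman ring and the C3 stereocentre are not affected.

Step 16
Reactants: 27 2,3,4,5-tetramethoxy-6-[(3S)-6,7,8-trimethoxychroman-3-yl]phenol
Product: 28 2,3,5-trimethoxy-6-[(3S)-6,7,8-trimethoxychroman-3-yl]cyclohexa-2,5-diene-1,4-dione (target)
Conditions: PhI(OAc)2 (1.1 equiv), MeCN/H2O (2:1), 0 °C
Reagents that add atoms: water, O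
Why: Oxidative demethylation of a para-methoxyphenol with iodine(III): the phenol is oxidised, water adds at the para carbon and methanol is lost to give the 1,4-quinone, while ring A (ethers only) is inert under these neutral conditions and the absence of base protects the C3 stereocentre next to the quinone.

Compound list
1 | 3,4,5-trimethoxyphenol | COc1cc(O)cc(OC)c1OC | starting material
2 | 5-(benzyloxy)-1,2,3-trimethoxybenzene | COc1cc(OCc2ccccc2)cc(OC)c1OC | intermediate
3 | 1-(benzyloxy)-2,6-dibromo-3,4,5-trimethoxybenzene | COc1c(Br)c(OCc2ccccc2)c(Br)c(OC)c1OC | intermediate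
4 | [2-(benzyloxy)-3-bromo-4,5,6-trimethoxyphenyl]lithium (formed in situ) | COc1c(Br)c(OCc2ccccc2)c([Li])c(OC)c1OC | intermediate
5 | lithium [2-(benzyloxy)-3-bromo-4,5,6-trimethoxyphenyl]trimethoxyborate (formed in situ) | [Li+].COc1c(Br)c(OCc2ccccc2)c([B-](OC)(OC)OC)c(OC)c1OC | intermediate
6 | 2-(benzyloxy)-3-bromo-4,5,6-trimethoxyphenol | COc1c(Br)c(OCc2ccccc2)c(O)c(OC)c1OC | intermediate
7 | 1-(benzyloxy)-2-bromo-3,4,5,6-tetramethoxybenzene | COc1c(Br)c(OCc2ccccc2)c(OC)c(OC)c1OC | intermediate
8 | ethyl bromoacetate | CCOC(=O)CBr | starting material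
9 | bromo(2-ethoxy-2-oxoethyl)zinc (formed in situ) | CCOC(=O)C[Zn]Br | intermediate
10 | ethyl [2-(benzyloxy)-3,4,5,6-tetramethoxyphenyl]acetate (formed in situ) | CCOC(=O)Cc1c(OC)c(OC)c(OC)c(OC)c1OCc1ccccc1 | intermediate
11 | [2-(benzyloxy)-3,4,5,6-tetramethoxyphenyl]acetic acid | OC(=O)Cc1c(OC)c(OC)c(OC)c(OC)c1OCc1ccccc1 | intermediate
12 | (4S)-4-benzyl-1,3-oxazolidin-2-one | O=C1N[C@@H](Cc2ccccc2)CO1 | starting material
13 | [2-(benzyloxy)-3,4,5,6-tetramethoxyphenyl]acetic pivalic anhydride (formed in situ) | CC(C)(C)C(=O)OC(=O)Cc1c(OC)c(OC)c(OC)c(OC)c1OCc1ccccc1 | intermediate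
14 | (4S)-4-benzyl-3-{[2-(benzyloxy)-3,4,5,6-tetramethoxyphenyl]acetyl}-1,3-oxazolidin-2-one | O=C(Cc1c(OC)c(OC)c(OC)c(OC)c1OCc1ccccc1)N1[C@@H](Cc2ccccc2)COC1=O | intermediate
15 | 2,3-dimethoxyphenol | COc1cccc(O)c1OC | starting material
16 | (2,3-dimethoxyphenoxy)tri(propan-2-yl)silane | COc1cccc(O[Si](C(C)C)(C(C)C)C(C)C)c1OC | intermediate
17 | {2,3-dimethoxy-4-[(triisopropylsilyl)oxy]phenyl}lithium (formed in situ) | [Li]c1ccc(O[Si](C(C)C)(C(C)C)C(C)C)c(OC)c1OC | intermediate
18 | {2,3-dimethoxy-4-[(triisopropylsilyl)oxy]phenyl}methanol | OCc1ccc(O[Si](C(C)C)(C(C)C)C(C)C)c(OC)c1OC | intermediate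
19 | [4-(bromomethyl)-2,3-dimethoxyphenoxy]tri(propan-2-yl)silane | BrCc1ccc(O[Si](C(C)C)(C(C)C)C(C)C)c(OC)c1OC | intermediate
20 | sodium (Z)-1-[(4S)-4-benzyl-2-oxo-1,3-oxazolidin-3-yl]-2-[2-(benzyloxy)-3,4,5,6-tetramethoxyphenyl]ethen-1-olate (formed in situ) | [Na]O/C(=C\c1c(OC)c(OC)c(OC)c(OC)c1OCc1ccccc1)N1[C@@H](Cc2ccccc2)COC1=O | intermediate
21 | (4S)-4-benzyl-3-[(2S)-2-[2-(benzyloxy)-3,4,5,6-tetramethoxyphenyl]-3-{2,3-dimethoxy-4-[(triisopropylsilyl)oxy]phenyl}propanoyl]-1,3-oxazolidin-2-one | O=C([C@@H](Cc1ccc(O[Si](C(C)C)(C(C)C)C(C)C)c(OC)c1OC)c1c(OC)c(OC)c(OC)c(OC)c1OCc1ccccc1)N1[C@@H](Cc2ccccc2)COC1=O | intermediate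
22 | (2S)-2-[2-(benzyloxy)-3,4,5,6-tetramethoxyphenyl]-3-{2,3-dimethoxy-4-[(triisopropylsilyl)oxy]phenyl}propan-1-ol | COc1c(OC)c(OCc4ccccc4)c([C@H](Cc2ccc(O[Si](C(C)C)(C(C)C)C(C)C)c(OC)c2OC)CO)c(OC)c1OC | intermediate
23 | 4-[(2S)-2-[2-(benzyloxy)-3,4,5,6-tetramethoxyphenyl]-3-hydroxypropyl]-2,3-dimethoxyphenol | COc1c(OC)c(OCc4ccccc4)c([C@H](Cc2ccc(O)c(OC)c2OC)CO)c(OC)c1OC | intermediate
24 | (3S)-3-[2-(benzyloxy)-3,4,5,6-tetramethoxyphenyl]-6,7-dimethoxy-1-oxaspiro[4.5]deca-6,9-dien-8-one (both spiro epimers; formed in situ) | O=C1C=CC2(C[C@@H](c3c(OC)c(OC)c(OC)c(OC)c3OCc3ccccc3)CO2)C(OC)=C1OC | intermediate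
25 | (3S)-3-[2-(benzyloxy)-3,4,5,6-tetramethoxyphenyl]-7,8-dimethoxychroman-6-ol | COc1c(OC)c(OCc4ccccc4)c([C@H]2COc3c(cc(O)c(OC)c3OC)C2)c(OC)c1OC | intermediate
26 | (3S)-3-[2-(benzyloxy)-3,4,5,6-tetramethoxyphenyl]-6,7,8-trimethoxychromane | COc1c(OC)c(OCc4ccccc4)c([C@H]2COc3c(cc(OC)c(OC)c3OC)C2)c(OC)c1OC | intermediate
27 | 2,3,4,5-tetramethoxy-6-[(3S)-6,7,8-trimethoxychroman-3-yl]phenol | COc1c(OC)c(O)c([C@H]2COc3c(cc(OC)c(OC)c3OC)C2)c(OC)c1OC | intermediate
28 | 2,3,5-trimethoxy-6-[(3S)-6,7,8-trimethoxychroman-3-yl]cyclohexa-2,5-diene-1,4-dione | COC1=C(OC)C(=O)C([C@H]2COc3c(cc(OC)c(OC)c3OC)C2)=C(OC)C1=O | target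

Total step count: 16. Longest linear sequence: 13 steps (steps 1–6 and 10–16, from 3,4,5-trimethoxyphenol); steps 7–9 form the three-step side branch to bromide 19.

Steps most likely to fail

Step 13. The activated spirodienone may ionise at the spiro C–O bond or decompose faster than the alkyl shift, or the oxidation may be diverted to an ortho position, so that material is lost instead of being ring-enlarged. The fallback makes the O1–C8a bond by cross-coupling instead of dearomatisation; it sets out from imide 14 and comes back at 26. Commercial (3,4,5-trimethoxyphenyl)methanol is brominated with NBS to (2-bromo-3,4,5-trimethoxyphenyl)methanol F1 and converted with PBr3 into 2-bromo-1-(bromomethyl)-3,4,5-trimethoxybenzene F2. Enolate 20, generated from 14 as in step 10, is alkylated with this bromide to (4S)-4-benzyl-3-[(2S)-2-[2-(benzyloxy)-3,4,5,6-tetramethoxyphenyl]-3-(2-bromo-3,4,5-trimethoxyphenyl)propanoyl]-1,3-oxazolidin-2-one F3. Reduction with LiBH4 gives (2S)-2-[2-(benzyloxy)-3,4,5,6-tetramethoxyphenyl]-3-(2-bromo-3,4,5-trimethoxyphenyl)propan-1-ol F4. Palladium-catalysed intramolecular aryl ether formation (Pd(OAc)2, a bulky di-tert-butyl biarylphosphine, Cs2CO3, toluene, 80 °C) then closes the pyran and should give 26 directly, so that steps 11–14 are bypassed.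

Step 5. Oxidative addition at the doubly ortho-substituted, electron-rich C–Br bond may be slow, so that protodebromination or self-condensation of the zinc enolate takes over. The fallback sets out from bromide 7 and comes back at acid 11. Bromine–lithium exchange (n-BuLi, THF, −78 °C) gives [2-(benzyloxy)-3,4,5,6-tetramethoxyphenyl]lithium F5, which opens oxirane in the presence of BF3·OEt2 to 2-[2-(benzyloxy)-3,4,5,6-tetramethoxyphenyl]ethan-1-ol F6. Oxidation with catalytic TEMPO and PhI(OAc)2 in MeCN/H2O passes through [2-(benzyloxy)-3,4,5,6-tetramethoxyphenyl]acetaldehyde F7 and should end at 11.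

Step 8. Deprotonation may occur at a ring position other than C4, the base may attack silicon, or the aryllithium may be captured sluggishly by polymeric formaldehyde. The fallback fixes the site by a halogen; it sets out from 2,3-dimethoxyphenol 15 and comes back at aryllithium 17. Para-selective bromination of the free phenol with Bu4NBr3 (CH2Cl2/MeOH, rt) should give 4-bromo-2,3-dimethoxyphenol F8, and silylation (TIPSCl, imidazole) gives (4-bromo-2,3-dimethoxyphenoxy)tri(propan-2-yl)silane F9. Bromine–lithium exchange (n-BuLi, THF, −78 °C) generates 17 at a defined position, and trapping with paraformaldehyde as in step 8 leads to 18.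

Further compounds
F1 | step 13 | (2-bromo-3,4,5-trimethoxyphenyl)methanol | OCc1cc(OC)c(OC)c(OC)c1Br
F2 | step 13 | 2-bromo-1-(bromomethyl)-3,4,5-trimethoxybenzene | BrCc1cc(OC)c(OC)c(OC)c1Br
F3 | step 13 | (4S)-4-benzyl-3-[(2S)-2-[2-(benzyloxy)-3,4,5,6-tetramethoxyphenyl]-3-(2-bromo-3,4,5-trimethoxyphenyl)propanoyl]-1,3-oxazolidin-2-one | O=C([C@@H](Cc1cc(OC)c(OC)c(OC)c1Br)c1c(OC)c(OC)c(OC)c(OC)c1OCc1ccccc1)N1[C@@H](Cc2ccccc2)COC1=O
F4 | step 13 | (2S)-2-[2-(benzyloxy)-3,4,5,6-tetramethoxyphenyl]-3-(2-bromo-3,4,5-trimethoxyphenyl)propan-1-ol | COc1c(OC)c(OCc4ccccc4)c([C@H](Cc2cc(OC)c(OC)c(OC)c2Br)CO)c(OC)c1OC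
F5 | step 5 | [2-(benzyloxy)-3,4,5,6-tetramethoxyphenyl]lithium | [Li]c1c(OC)c(OC)c(OC)c(OC)c1OCc1ccccc1
F6 | step 5 | 2-[2-(benzyloxy)-3,4,5,6-tetramethoxyphenyl]ethan-1-ol | OCCc1c(OC)c(OC)c(OC)c(OC)c1OCc1ccccc1
F7 | step 5 | [2-(benzyloxy)-3,4,5,6-tetramethoxyphenyl]acetaldehyde | O=CCc1c(OC)c(OC)c(OC)c(OC)c1OCc1ccccc1
F8 | step 8 | 4-bromo-2,3-dimethoxyphenol | COc1c(Br)ccc(O)c1OC
F9 | step 8 | (4-bromo-2,3-dimethoxyphenoxy)tri(propan-2-yl)silane | COc1c(Br)ccc(O[Si](C(C)C)(C(C)C)C(C)C)c1OC
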